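**Strategy.** Ring B, the gem-dimethyl dihydropyran fused to the second quinolone (O–CMe2–C-b–C-c–C-3′=C-4′), is dissected at three bonds: C-b–CMe2, C-c–C-3′ and O–CMe2. This exploits that C-c is the anomeric O–CH carbon of pyran ring A and C-b its neighbour. Both are therefore latent in the enol ether C-b=C-c of a 4H-pyrano[3,2-c]quinolinone, while CMe2–O is acetone at the ketal level. In one pot, enol ether 12, 2,2-dimethoxypropane and 4-hydroxyquinolone 6 are joined in a [2+1+3] annulation that sets C-b and C-c. Enol ether 12 comes from the same quinolone 6 by an iminium-catalysed Michael addition to an enal, which sets C-a.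

Key step: step 6

Remark: C-a is the isobutyl-bearing CH, C-b the ring-fusion CH on CMe2, C-c the ring-fusion O–CH (target: C-a S, C-b S, C-c R); compounds 1, 4, 7, 8, 13 and (R)-α,α-diphenylprolinol trimethylsilyl ether are taken as commercial.

**Step 1**
Reactants: 1 2,3-dimethoxyaniline
Product: 3 2,3-dimethoxy-N-methylaniline, via N-methoxymethyl aminal 2 (not isolated)
Conditions: (CH2O)n, NaOMe, MeOH, reflux; then NaBH4, reflux
Reagents that add atoms: paraformaldehyde (as formaldehyde) C=O
Why: Mono-N-methylation by reductive amination: the aniline condenses with formaldehyde and methoxide to the aminal 2, which NaBH4 reduces through the iminium ion, so that dimethylation should not occur.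

**Step 2**
Reactants: 3 2,3-dimethoxy-N-methylaniline; 4 bis(2,4,6-trichlorophenyl) malonate
Product: 6 4-hydroxy-7,8-dimethoxy-1-methylquinolin-2(1H)-one, via malonamate aryl ester 5 (not isolated)
Conditions: neat melt (1:1), 200–220 °C; Et2O trituration
Reagents that add atoms: none
Why: Thermal cyclocondensation with an activated malonate: N-acylation to 5, loss of the second trichlorophenol to the acylketene and intramolecular Friedel–Crafts acylation at the only free ortho position (para to the 3-OMe) should give the 4-hydroxy-2-quinolone directly.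

**Step 3**
Reactants: 7 3-methylbutanal; 8 (triphenylphosphoranylidene)acetaldehyde
Product: 9 (E)-5-methylhex-2-enal
Conditions: toluene, 80 °C (7 in excess)
Reagents that add atoms: none
Why: Wittig olefination with a stabilized formyl ylide should give the E-enal; keeping the ylide limiting suppresses a second homologation.

**Step 4**
Reactants: 6 4-hydroxy-7,8-dimethoxy-1-methylquinolin-2(1H)-one; 9 (E)-5-methylhex-2-enal
Product: 11 (4S)-2-hydroxy-7,8-dimethoxy-6-methyl-4-(2-methylpropyl)-2,3,4,6-tetrahydro-5H-pyrano[3,2-c]quinolin-5-one (anomeric mixture), via Michael adduct aldehyde 10 (not isolated)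
Conditions: (R)-α,α-diphenylprolinol TMS ether (10 mol %), PhCO2H (10 mol %), CH2Cl2, rt
Reagents that add atoms: none
Why: Iminium-ion organocatalysis with a diarylprolinol silyl ether: C-3 of 6 adds in a Michael reaction to the E, s-trans iminium ion on the face anti to the CPh2OTMS group, which for the (R)-catalyst is the Si face of C-3 of 9 and sets S at C-a, and aldehyde 10 closes to lactol 11 by hemiacetalisation.

**Step 5**
Reactants: 11 lactol
Product: 12 (4S)-7,8-dimethoxy-6-methyl-4-(2-methylpropyl)-4,6-dihydro-5H-pyrano[3,2-c]quinolin-5-one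
Conditions: TsOH·H2O (5 mol %), toluene, 4 Å MS, 90 °C
Reagents that add atoms: none
Why: Acid-catalysed dehydration of a lactol (E1 through the ring oxocarbenium ion, water taken up by the sieves) should give the cyclic enol ether, and C-a is not involved and keeps its configuration.

**Step 6**
Reactants: 12 enol ether; 13 2,2-dimethoxypropane; 6 4-hydroxy-7,8-dimethoxy-1-methylquinolin-2(1H)-one
Product: 16 CNP0275598.1 (the target), via bis-methoxy acetal 14 (not isolated), via C-glycoside methyl ether 15 (not isolated)
Conditions: 13 (3 equiv), TMSOTf (0.2 equiv), CH2Cl2, −78 to −40 °C; excess 13 removed in vacuo; then 6 (1.3 equiv), TfOH (0.2 equiv), MeCN, 0 to 40 °C (one pot)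
Reagents that add atoms: none
Why: TMSOTf ionizes ketal 13 to the 2-methoxyprop-2-yl cation, which the enol ether carbon C-b of 12 attacks on the face anti to the pseudo-axial isobutyl group at C-a, and methoxide transfer gives acetal 14; TfOH then re-forms the oxocarbenium ion at C-c at 0 °C, C-3 of 6 adds to it to give 15, and only on warming does the tertiary methyl ether ionize so that the quinolone 4-OH captures the tertiary cation. The closest known reaction types are the Lewis-acid acetal–enol ether addition (Mukaiyama-type), the Friedel–Crafts C-alkylation of 4-hydroxy-2-quinolones and 4-hydroxycoumarins by cyclic oxocarbenium ions, and the acid-mediated closure of 3-prenyl-4-hydroxyquinolones to 2,2-dimethyldihydropyrans, which together amount to a [2+1+3] annulation. Ring B is closed last by the O–CMe2 bond in a 6-exo SN1 capture, equivalent to a Markovnikov 6-exo-trig hydroalkoxylation of the isopropenyl elimination product that stays in equilibrium with the cation. C-b is set by 1,2-induction from C-a (anti addition, trans), and C-c is set by the ring closure itself: 15 should stay epimerizable at C-c through reversible opening of the ring-A O–C-c bond to a quinone-methide-type cation, and only the epimer with the quinolone cis to the CMe2 arm can reach the tertiary cation in the half-chair that keeps the isobutyl group pseudo-axial, which gives the cis ring fusion. The step needs the ketal cation to meet the enol ether and not 6 (6 would lead through its isopropylidene quinone methide to the regioisomeric C-3′–CMe2 pyran), which the order of addition and the removal of excess 13 secure; it also needs C-alkylation at C-c before O-alkylation at CMe2, which the reversibility of the O-glycoside and the easier ionization of the acetal than of the tertiary ether secure.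

**Compound list**
1 | 2,3-dimethoxyaniline | Nc1cccc(OC)c1OC | starting material
2 | N-(methoxymethyl)-2,3-dimethoxyaniline (not isolated) | COCNc1cccc(OC)c1OC | intermediate
3 | 2,3-dimethoxy-N-methylaniline | CNc1cccc(OC)c1OC | intermediate
4 | bis(2,4,6-trichlorophenyl) malonate | O=C(CC(=O)Oc1c(Cl)cc(Cl)cc1Cl)Oc1c(Cl)cc(Cl)cc1Cl | starting material
5 | 2,4,6-trichlorophenyl 3-[(2,3-dimethoxyphenyl)(methyl)amino]-3-oxopropanoate (not isolated) | CN(C(=O)CC(=O)Oc1c(Cl)cc(Cl)cc1Cl)c1cccc(OC)c1OC | intermediate
6 | 4-hydroxy-7,8-dimethoxy-1-methylquinolin-2(1H)-one | COc1ccc2c(O)cc(=O)n(C)c2c1OC | intermediate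
7 | 3-methylbutanal | CC(C)CC=O | starting material
8 | (triphenylphosphoranylidene)acetaldehyde | O=CC=P(c1ccccc1)(c1ccccc1)c1ccccc1 | starting material
9 | (E)-5-methylhex-2-enal | CC(C)C/C=C/C=O | intermediate
10 | (3S)-3-(4-hydroxy-7,8-dimethoxy-1-methyl-2-oxo-1,2-dihydroquinolin-3-yl)-5-methylhexanal (not isolated) | COc1ccc2c(O)c([C@@H](CC(C)C)CC=O)c(=O)n(C)c2c1OC | intermediate
11 | (4S)-2-hydroxy-7,8-dimethoxy-6-methyl-4-(2-methylpropyl)-2,3,4,6-tetrahydro-5H-pyrano[3,2-c]quinolin-5-one (anomeric mixture) | COc1ccc2c3c(c(=O)n(C)c2c1OC)[C@@H](CC(C)C)CC(O)O3 | intermediate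
12 | (4S)-7,8-dimethoxy-6-methyl-4-(2-methylpropyl)-4,6-dihydro-5H-pyrano[3,2-c]quinolin-5-one | COc1ccc2c3c(c(=O)n(C)c2c1OC)[C@@H](CC(C)C)C=CO3 | intermediate
13 | 2,2-dimethoxypropane | COC(C)(C)OC | starting material
14 | (3R,4S)-2,7,8-trimethoxy-3-(2-methoxypropan-2-yl)-6-methyl-4-(2-methylpropyl)-2,3,4,6-tetrahydro-5H-pyrano[3,2-c]quinolin-5-one (anomeric mixture, not isolated) | COc1ccc2c3c(c(=O)n(C)c2c1OC)[C@@H](CC(C)C)[C@H](C(C)(C)OC)C(OC)O3 | intermediate
15 | (2R,3S,4S)-2-(4-hydroxy-7,8-dimethoxy-1-methyl-2-oxo-1,2-dihydroquinolin-3-yl)-7,8-dimethoxy-3-(2-methoxypropan-2-yl)-6-methyl-4-(2-methylpropyl)-2,3,4,6-tetrahydro-5H-pyrano[3,2-c]quinolin-5-one (not isolated) | COc1ccc2c3c(c(=O)n(C)c2c1OC)[C@@H](CC(C)C)[C@H](C(C)(C)OC)[C@@H](O3)c1c(O)c2ccc(OC)c(OC)c2n(C)c1=O | intermediate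
16 | CNP0275598.1, cis-fused bis(pyranoquinolinone), C-a S, C-b S, C-c R | COc1ccc2c3c(c(=O)n(C)c2c1OC)[C@@H](CC(C)C)[C@H]1[C@@H](O3)c2c(c3ccc(OC)c(OC)c3n(C)c2=O)OC1(C)C | target

**Step count.** Total: 6 steps. Longest linear sequence: 5 steps (steps 1, 2, 4, 5, 6); step 3 is a one-step branch, and quinolone 6 enters twice.

**Steps most likely to fail**

Step 6. Three processes may defeat it. The β-methoxy oxocarbenium ion re-formed at C-c may fragment back to the enol ether and the ketal cation before 6 captures it. The first C–C bond may form sluggishly, because the enol ether oxygen is a vinylogous ester oxygen. Ring closure may run through the diequatorial conformer to the trans-fused epimer at C-c. The fallback sets out from 12 and 6 and comes back at 16. Enol ether 12 is added to TiCl4-activated acetone (CH2Cl2, −78 °C; MeOH/Et3N quench of the α-chloro ether) to give (3R,4S)-3-(2-hydroxypropan-2-yl)-2,7,8-trimethoxy-6-methyl-4-(2-methylpropyl)-2,3,4,6-tetrahydro-5H-pyrano[3,2-c]quinolin-5-one F1. Quinolone 6 is converted with POCl3 into 4-chloro-7,8-dimethoxy-1-methylquinolin-2(1H)-one F2. The potassium alkoxide of F1 (KHMDS, THF/DMF) displaces chloride from F2 by SNAr to give the tertiary quinolin-4-yl ether F3, so the O–CMe2 connectivity is fixed before any cation is made. BF3·OEt2 then ionizes only the anomeric methoxy group, and C-3 of the tethered quinolone closes ring B by an intramolecular Friedel–Crafts (oxa-Pictet–Spengler-type) reaction to give 16. The aryloxy group is a poor donor for fragmentation, and the tether should allow only the cis fusion.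

Step 4. Two processes may defeat it: competing 1,2-addition (Knoevenagel condensation, then oxa-6π-electrocyclization to a 2H-pyran), and insufficient facial discrimination with a β-alkyl enal. The fallback sets out from 6 and 9 and comes back at 11. Oxidative N-heterocyclic-carbene catalysis (chiral aminoindanol-derived N-mesityl triazolium salt, DBU, 3,3′,5,5′-tetra-tert-butyldiphenoquinone, toluene, rt) turns 9 into the α,β-unsaturated acyl azolium ion. Quinolone 6 adds to it in a Michael/lactonization sequence to give (4S)-7,8-dimethoxy-6-methyl-4-(2-methylpropyl)-3,4-dihydro-2H-pyrano[3,2-c]quinoline-2,5(6H)-dione F4. DIBAL-H (CH2Cl2, −78 °C) reduces the enol lactone to lactol 11.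

Step 5. Two processes may defeat it: acid-mediated self-condensation of the enol ether with unreacted lactol, and partial racemization through retro-Michael opening of the open-chain form on heating. The fallback sets out from 11 and comes back at 12. PhSH/BF3·OEt2 (CH2Cl2, −20 °C) gives (4S)-7,8-dimethoxy-6-methyl-4-(2-methylpropyl)-2-(phenylsulfanyl)-2,3,4,6-tetrahydro-5H-pyrano[3,2-c]quinolin-5-one F5. mCPBA (CH2Cl2, −78 °C) gives the corresponding 2-(benzenesulfinyl) compound F6. Thermal syn-elimination of the sulfoxide (toluene, 90 °C, iPr2NEt) gives 12 under non-acidic conditions.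

**Further compounds**
F1 | step 6 | (3R,4S)-3-(2-hydroxypropan-2-yl)-2,7,8-trimethoxy-6-methyl-4-(2-methylpropyl)-2,3,4,6-tetrahydro-5H-pyrano[3,2-c]quinolin-5-one | COc1ccc2c3c(c(=O)n(C)c2c1OC)[C@@H](CC(C)C)[C@H](C(C)(C)O)C(OC)O3
F2 | step 6 | 4-chloro-7,8-dimethoxy-1-methylquinolin-2(1H)-one | COc1ccc2c(Cl)cc(=O)n(C)c2c1OC
F3 | step 6 | (3R,4S)-3-{2-[(7,8-dimethoxy-1-methyl-2-oxo-1,2-dihydroquinolin-4-yl)oxy]propan-2-yl}-2,7,8-trimethoxy-6-methyl-4-(2-methylpropyl)-2,3,4,6-tetrahydro-5H-pyrano[3,2-c]quinolin-5-one | COc1ccc2c3c(c(=O)n(C)c2c1OC)[C@@H](CC(C)C)[C@H](C(C)(C)Oc1cc(=O)n(C)c2c(OC)c(OC)ccc12)C(OC)O3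
F4 | step 4 | (4S)-7,8-dimethoxy-6-methyl-4-(2-methylpropyl)-3,4-dihydro-2H-pyrano[3,2-c]quinoline-2,5(6H)-dione | COc1ccc2c3c(c(=O)n(C)c2c1OC)[C@@H](CC(C)C)CC(=O)O3
F5 | step 5 | (4S)-7,8-dimethoxy-6-methyl-4-(2-methylpropyl)-2-(phenylsulfanyl)-2,3,4,6-tetrahydro-5H-pyrano[3,2-c]quinolin-5-one | COc1ccc2c3c(c(=O)n(C)c2c1OC)[C@@H](CC(C)C)CC(Sc1ccccc1)O3
F6 | step 5 | (4S)-2-(benzenesulfinyl)-7,8-dimethoxy-6-methyl-4-(2-methylpropyl)-2,3,4,6-tetrahydro-5H-pyrano[3,2-c]quinolin-5-one | COc1ccc2c3c(c(=O)n(C)c2c1OC)[C@@H](CC(C)C)CC(S(=O)c1ccccc1)O3
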